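**Retrosynthetic overview**

1. Feature: oxirane carbon C2 is quaternary and carries the aryl ring, ring oxygen O1 and two one-carbon oxygenated arms (ring C3H2 and exocyclic CH2OAc). It is stereogenic only because these arms differ, so it maps onto a prochiral ArC(OH)(CH2Cl)2.
2. Target 12 ⇐ chlorohydrin acetate 11 (tertiary O closes onto the remaining CH2Cl) ⇐ (R)-2-aryl-2-(chloromethyl)oxirane 10 (acetate opens the oxirane CH2; arms exchanged, no bond to C2 broken).
3. 10 ⇐ prochiral bis(chloromethyl) carbinol 9 by halohydrin-dehalogenase closure of one enantiotopic CH2Cl arm, which sets the only stereocentre.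
4. 9 ⇐ aryl–C bond between the aryllithium from bis-silylated 4-bromo-3-hydroxybenzyl alcohol and 1,3-dichloroacetone, then silyl-to-isobutyryl exchange.
5. Ring order: the benzene ring is bought; the oxirane is the only ring made. It is closed on one arm in step 6, opened in step 7 and closed again on the other arm in step 8.

Key step: step 6

Assumption: the sense of arm selection by a given halohydrin dehalogenase on this substrate cannot be predicted, so it is assumed that screening of HheC-type and enantiocomplementary variants provides one that delivers the (R)-oxirane 10.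

**Route**

Step 1
Reactants: 1 methyl 4-bromo-3-hydroxybenzoate
Product: 2 2-bromo-5-(hydroxymethyl)phenol
Conditions: i-Bu2AlH (3.5 equiv), THF, −78 → 0 °C; aq potassium sodium tartrate work-up
Reagents that add atoms: none
Why: Hydride reduction of the ester to the primary alcohol; the phenol is first converted to its aluminium phenoxide and the aryl bromide is inert to i-Bu2AlH at this temperature.

Step 2
Reactants: 2 2-bromo-5-(hydroxymethyl)phenol
Product: 3 {2-bromo-5-{[tri(propan-2-yl)silyloxy]methyl}phenoxy}tri(propan-2-yl)silane
Conditions: TIPSCl (2.4 equiv), imidazole, DMAP (cat.), DMF, rt → 40 °C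
Reagents that add atoms: chlorotri(propan-2-yl)silane (TIPSCl), CC(C)[Si](Cl)(C(C)C)C(C)C
Why: Imidazole-promoted silylation of phenol and primary alcohol; the bulky triisopropylsilyl group on the phenol oxygen is chosen so that the later ortho-lithiated species resists 1,3-O→C silyl shift.

Step 3
Reactants: 3 {2-bromo-5-{[tri(propan-2-yl)silyloxy]methyl}phenoxy}tri(propan-2-yl)silane; 4 bis(chloromethyl) ketone (1,3-dichloroacetone)
Product: 6 bis-silylated dichlorocarbinol 1,3-dichloro-2-{2-[tri(propan-2-yl)silyloxy]-4-{[tri(propan-2-yl)silyloxy]methyl}phenyl}propan-2-ol, via aryllithium 5 (not isolated)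
Conditions: n-BuLi (1.05 equiv), THF, −78 °C, 10 min; then 4 (1.2 equiv), −78 °C; AcOH quench at −78 °C
Reagents that add atoms: none
Why: Bromine–lithium exchange followed by 1,2-addition of the aryllithium to the ketone is the established entry to 2-aryl-1,3-dichloropropan-2-ols, and the cold acidic quench protonates the lithium alkoxide before it can displace chloride.

Step 4
Reactants: 6 bis-silylated dichlorocarbinol
Product: 7 1,3-dichloro-2-[2-hydroxy-4-(hydroxymethyl)phenyl]propan-2-ol
Conditions: Bu4NF (3 equiv), AcOH (4.5 equiv), THF, 0 °C → rt; crude product taken on directly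
Reagents that add atoms: none
Why: Fluoride desilylation buffered with acetic acid, so that neither the phenoxide (which could attack a CH2Cl arm in a 5-exo-tet sense) nor the tertiary alkoxide (which would close a racemic oxirane) is present in meaningful concentration.

Step 5
Reactants: 7 1,3-dichloro-2-[2-hydroxy-4-(hydroxymethyl)phenyl]propan-2-ol; 8 isobutyric anhydride
Product: 9 2-(1,3-dichloro-2-hydroxypropan-2-yl)-5-{[(2-methylpropanoyl)oxy]methyl}phenyl 2-methylpropanoate (prochiral)
Conditions: 8 (2.2 equiv), pyridine, DMAP (5 mol%), CH2Cl2, −10 → 0 °C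
Reagents that add atoms: none
Why: DMAP-catalysed acylation takes the phenol and the primary benzylic alcohol, whereas the tertiary carbinol flanked by two CH2Cl groups and an ortho-substituted ring is too hindered and too weakly nucleophilic to react at 0 °C, and pyridine is too weak a base to trigger chloride displacement.

Step 6
Reactants: 9 2-(1,3-dichloro-2-hydroxypropan-2-yl)-5-{[(2-methylpropanoyl)oxy]methyl}phenyl 2-methylpropanoate
Product: 10 2-[(2R)-2-(chloromethyl)oxiran-2-yl]-5-{[(2-methylpropanoyl)oxy]methyl}phenyl 2-methylpropanoate
Conditions: purified halohydrin dehalogenase (HheC-type variant chosen by screening for the (R)-oxirane), K2HPO4/KH2PO4 buffer (0.5 M, pH 7.5) / n-heptane–MTBE two-phase, 25 °C, stopped before equilibrium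
Reagents that add atoms: none
Why: Proposed new method: no halohydrin dehalogenase has been shown to desymmetrise a tertiary 2-aryl-1,3-dichloropropan-2-ol, but the step asks only for the enzyme's native chemistry: the tyrosine of the serine–tyrosine–arginine triad takes the carbinol proton while one CH2Cl sits in the halide pocket anti to the oxygen, and the oxygen displaces chloride in an intramolecular SN2 step. The closest known reactions are the enzymatic conversion of prochiral 1,3-dichloropropan-2-ol into enantioenriched epichlorohydrin and the acceptance of tertiary 2-methyl chlorohydrins and their 2,2-disubstituted oxiranes by HheC-type enzymes. The oxirane closes in the 3-exo-tet mode. The quaternary carbon becomes stereogenic solely through the choice between the two enantiotopic CH2Cl arms, and this choice is under catalyst control: with the aryl ring lodged in the hydrophobic pocket only one arm should reach the halide site, and the arm closed here is the one that later becomes the acetoxymethyl arm. The step needs enantiotopic-group selectivity plus chemoselectivity over uncatalysed closure, ester hydrolysis and acyl shift to the free tertiary OH; near-neutral pH, esterase-free purified enzyme and the hindered isobutyryl groups should secure the latter. Because chloride-mediated reopening leads back to prochiral 9 and would give racemic 10 at equilibrium, 10 is withdrawn continuously into the organic phase and the reaction is stopped before equilibrium.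

Step 7
Reactants: 10 2-[(2R)-2-(chloromethyl)oxiran-2-yl]-5-{[(2-methylpropanoyl)oxy]methyl}phenyl 2-methylpropanoate
Product: 11 2-[(2R)-1-(acetyloxy)-3-chloro-2-hydroxypropan-2-yl]-5-{[(2-methylpropanoyl)oxy]methyl}phenyl 2-methylpropanoate
Conditions: AcOH (5 equiv), Bu4NOAc (0.2 equiv), MeCN, 50 °C
Reagents that add atoms: acetic acid, CC(=O)O
Why: Carboxylate opening of a 2,2-disubstituted oxirane at its CH2 by SN2, with acetate regenerated by proton transfer from AcOH; the quaternary benzylic carbon cannot be attacked in an SN2 sense, its ionisation is disfavoured by the CH2Cl group in this weakly acidic halide-free medium, the neopentyl-type CH2Cl is unreactive, and C2 keeps its configuration because no bond to it is broken.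

Step 8
Reactants: 11 2-[(2R)-1-(acetyloxy)-3-chloro-2-hydroxypropan-2-yl]-5-{[(2-methylpropanoyl)oxy]methyl}phenyl 2-methylpropanoate
Product: 12 [(2S)-2-(2-[(2-methylpropanoyl)oxy]-4-{[(2-methylpropanoyl)oxy]methyl}phenyl)oxiran-2-yl]methyl acetate (target)
Conditions: Cs2CO3 (1.5 equiv), dry MeCN, 0 °C → rt
Reagents that add atoms: none
Why: Intramolecular Williamson reaction (3-exo-tet) of the tertiary alkoxide on the remaining CH2Cl, the standard conversion of a chlorohydrin ester into a glycidyl ester, which is expected to outrun acyl transfer from the neighbouring acetate or aryl isobutyrate under anhydrous carbonate conditions; C2 is untouched, and the descriptor changes from R to S only because the arm priorities change.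

**Compound list**

1 | methyl 4-bromo-3-hydroxybenzoate | COC(=O)c1ccc(Br)c(O)c1 | starting material
2 | 2-bromo-5-(hydroxymethyl)phenol | OCc1ccc(Br)c(O)c1 | intermediate
3 | {2-bromo-5-{[tri(propan-2-yl)silyloxy]methyl}phenoxy}tri(propan-2-yl)silane | CC(C)[Si](OCc1ccc(Br)c(O[Si](C(C)C)(C(C)C)C(C)C)c1)(C(C)C)C(C)C | intermediate
4 | bis(chloromethyl) ketone (1,3-dichloroacetone) | O=C(CCl)CCl | starting material
5 | {2-[tri(propan-2-yl)silyloxy]-4-{[tri(propan-2-yl)silyloxy]methyl}phenyl}lithium | [Li]c1ccc(CO[Si](C(C)C)(C(C)C)C(C)C)cc1O[Si](C(C)C)(C(C)C)C(C)C | intermediate (not isolated)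
6 | 1,3-dichloro-2-{2-[tri(propan-2-yl)silyloxy]-4-{[tri(propan-2-yl)silyloxy]methyl}phenyl}propan-2-ol | OC(CCl)(CCl)c1ccc(CO[Si](C(C)C)(C(C)C)C(C)C)cc1O[Si](C(C)C)(C(C)C)C(C)C | intermediate
7 | 1,3-dichloro-2-[2-hydroxy-4-(hydroxymethyl)phenyl]propan-2-ol | OCc1ccc(C(O)(CCl)CCl)c(O)c1 | intermediate
8 | isobutyric anhydride | CC(C)C(=O)OC(=O)C(C)C | starting material
9 | 2-(1,3-dichloro-2-hydroxypropan-2-yl)-5-{[(2-methylpropanoyl)oxy]methyl}phenyl 2-methylpropanoate | OC(CCl)(CCl)c1ccc(COC(=O)C(C)C)cc1OC(=O)C(C)C | intermediate
10 | 2-[(2R)-2-(chloromethyl)oxiran-2-yl]-5-{[(2-methylpropanoyl)oxy]methyl}phenyl 2-methylpropanoate | ClC[C@@]1(c2ccc(COC(=O)C(C)C)cc2OC(=O)C(C)C)CO1 | intermediate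
11 | 2-[(2R)-1-(acetyloxy)-3-chloro-2-hydroxypropan-2-yl]-5-{[(2-methylpropanoyl)oxy]methyl}phenyl 2-methylpropanoate | ClC[C@@](O)(c1ccc(COC(=O)C(C)C)cc1OC(=O)C(C)C)COC(C)=O | intermediate
12 | [(2S)-2-(2-[(2-methylpropanoyl)oxy]-4-{[(2-methylpropanoyl)oxy]methyl}phenyl)oxiran-2-yl]methyl acetate | CC(=O)OC[C@]1(c2ccc(COC(=O)C(C)C)cc2OC(=O)C(C)C)CO1 | target

**Step count**

Total steps: 8. Longest linear sequence: 8 steps (1 → 12).

**Steps most likely to fail**

Step 6. The enzyme may fail to bind or turn over the hindered, ortho-substituted tertiary carbinol, or may discriminate the two chloromethyl arms poorly. Slow turnover would also let uncatalysed closure, ester hydrolysis or chloride-mediated reopening erode the enantiomeric purity. The fallback uses known chemistry, sets out from 2 and comes back to the route at 12. Diol 2 would be acylated on both oxygens with 8 (pyridine, DMAP, CH2Cl2) to give 2-bromo-5-{[(2-methylpropanoyl)oxy]methyl}phenyl 2-methylpropanoate F1. A Stille coupling of F1 with 2-(tributylstannyl)prop-2-en-1-ol (Pd(PPh3)4, CuI, DMF, 80 °C, no added base) should give the 2-arylallyl alcohol 2-(3-hydroxyprop-1-en-2-yl)-5-{[(2-methylpropanoyl)oxy]methyl}phenyl 2-methylpropanoate F2. Sharpless asymmetric epoxidation of F2 (Ti(OiPr)4 10 mol%, D-(−)-diisopropyl tartrate 12 mol%, t-BuOOH, 4 Å molecular sieves, CH2Cl2, −20 °C) should give 2-[(2R)-2-(hydroxymethyl)oxiran-2-yl]-5-{[(2-methylpropanoyl)oxy]methyl}phenyl 2-methylpropanoate F3. D-(−)-tartrate is chosen because it is the ligand series that leads to (R)-glycidol from allyl alcohol, and the aryl group takes the place of hydrogen as the lowest-ranked substituent. Acetylation of F3 (Ac2O, pyridine, 0 °C, best carried out without isolating the sensitive epoxy alcohol) would give 12; the descriptor becomes S through the change in arm priority alone.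

Step 7. Partial ionisation at the benzylic oxirane carbon under the acidic buffer could divert the opening to the quaternary carbon with loss of configuration, or lead to a 1,2-shift to carbonyl compounds. Attack at the hindered CH2 may also be too slow at a temperature the aryl ester tolerates. The fallback sets out from 10 and comes back to the route at 12. The acid-buffered chlorohydrin stage would be abandoned in favour of an acid-free anionic relay. Anhydrous CsOAc with 18-crown-6 in MeCN at 40–60 °C should deliver acetate to the oxirane CH2, and the cesium alkoxide of 11 so formed should close at once onto CH2Cl. This is the classical carboxylate-salt synthesis of glycidyl esters from epichlorohydrin. It gives 12 in one operation, with no Brønsted acid present to promote ionisation and no new isolated compound.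

Step 3. Proton transfer from the enolisable, base-sensitive chloroketone to the aryllithium would return the debrominated arene, and collapse of the adduct alkoxide onto a chloromethyl arm would give a racemic oxirane. The fallback sets out from 3 and comes back to the route at 6, building the carbinol by two additions to partners that do not suffer these processes. Aryllithium 5, generated as before, would be acylated with 2-chloro-N-methoxy-N-methylacetamide (THF, −78 °C) to give the α-chloro ketone 2-chloro-1-{2-[tri(propan-2-yl)silyloxy]-4-{[tri(propan-2-yl)silyloxy]methyl}phenyl}ethan-1-one F4. Chloromethyllithium F5, generated in the presence of F4 from chloroiodomethane and MeLi·LiBr at −78 °C, should add to the ketone (carbenoid homologation to a chlorohydrin). A cold AcOH quench would then give 6.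

**Further compounds**

F1 | step 6 | 2-bromo-5-{[(2-methylpropanoyl)oxy]methyl}phenyl 2-methylpropanoate | CC(C)C(=O)OCc1ccc(Br)c(OC(=O)C(C)C)c1
F2 | step 6 | 2-(3-hydroxyprop-1-en-2-yl)-5-{[(2-methylpropanoyl)oxy]methyl}phenyl 2-methylpropanoate | C=C(CO)c1ccc(COC(=O)C(C)C)cc1OC(=O)C(C)C
F3 | step 6 | 2-[(2R)-2-(hydroxymethyl)oxiran-2-yl]-5-{[(2-methylpropanoyl)oxy]methyl}phenyl 2-methylpropanoate | OC[C@]1(c2ccc(COC(=O)C(C)C)cc2OC(=O)C(C)C)CO1
F0 | step 7 | none | none
F4 | step 3 | 2-chloro-1-{2-[tri(propan-2-yl)silyloxy]-4-{[tri(propan-2-yl)silyloxy]methyl}phenyl}ethan-1-one | O=C(CCl)c1ccc(CO[Si](C(C)C)(C(C)C)C(C)C)cc1O[Si](C(C)C)(C(C)C)C(C)C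
F5 | step 3 | chloromethyllithium | [Li]CCl
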